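Which of Sunday's and Friday's flasks ends with the longer chains after 4.0 min?

all flasks: initiator 1 mol%
- beta: free monomer 1.3 M; protic impurity 0.45 M; run made earlier
- zeta: free monomer 1.9 M; protic impurity 0.45 M; run made earlier
- delta: free monomer 3 M; protic impurity 0.45 M; run made earlier
- Sunday's: free monomer 1.5 M; protic impurity 0.450 M; time 4.0 min
- Friday's: free monomer 2.5 M; protic impurity 0.450 M; time 4.0 min

| run | time / s | monomer in chains / % |
|---|---|---|
| beta | 10.0 | 0.8 |
| beta | 30.0 | 2.7 |
| beta | 60.0 | 5.7 |
| beta | 80.0 | 7.6 |
| beta | 120 | 11.4 |
| zeta | 10.0 | 1.0 |
| zeta | 20.0 | 2.4 |
| zeta | 30.0 | 3.5 |
| zeta | 60.0 | 11.8 |
| zeta | 120 | 22.0 |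
| delta | 10.0 | 2.6 |
| delta | 30.0 | 9.0 |
| delta | 60.0 | 21.0 |
| delta | 80.0 | 28.3 |
| delta | 120 | 39.7 |

(readings scatter by 0.5 percentage points)

1. which of the two ends with the longer chains by the average number of monomer units in a chain (chains begun, living or dead) ("neither" if they lie within 10 %) (Sunday's / Friday's / neither)
2. average number of monomer units in a chain (chains begun, living or dead) at the end, Sunday's
3. average number of monomer units in a chain (chains begun, living or dead) at the end, Friday's

- the average divides the monomer in chains by the number of chains begun, living and dead together
- candidate steps: free monomer + initiator -> living end + monomer in chains; protic impurity + free monomer -> quenched substrate; free monomer + living end -> monomer in chains + living end; monomer in chains + living end -> free monomer + living end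
- the earlier runs do not show the number of chains; that part of a forecast is a guess

The bench rule takes each initiator molecule as one chain, so the average length is the fraction of monomer in chains divided by the loading. If the whole charge could enter chains, that gives 100 units in either flask. The earlier runs do not show the number of chains, so this part is a guess.

That figure stops working where quenching takes a visible part of the charge. Sunday's has 30.0 % as its toll, the share of charged free monomer lost to quenching, [protic impurity]/[free monomer] at the start. Friday's toll is 18.0 %. The toll is a ratio of charges, so time drops out. It treats the protic impurity as the limiting reagent of quenching, and [protic impurity] is less than [free monomer] in both flasks.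

My ceilings are therefore 70.0 units for Sunday's and 82.0 for Friday's, a ratio of 1.17. They are ceilings, not lengths: the delta run's last reading, 39.7 %, is lower than its own available share of 85.0 %. That last reading is also higher than the beta run's 11.4 %, so the richer charge climbs faster. I commit to Friday's, with both lengths under their ceilings.

The forecast says Friday's, with 31 units for Sunday's and 52 for Friday's. Its ground is: “The impurity appears to take a fixed 0.45 M of monomer fairly quickly, which hurts dilute runs most”. Its numbers are lengths at the end, where mine are ceilings.

The flask gives Friday's, with 29.7 units for Sunday's and 52.9 for Friday's, so the forecast stands on the direction and on both lengths.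

    free monomer + initiator → living end + monomer in chains (k = 0.0300 /M/s)
    protic impurity + free monomer → quenched substrate (k = 0.110 /M/s)
    free monomer + living end → monomer in chains + living end, rate k3*[living end]*[free monomer] (k = 0.210 /M/s)
    monomer in chains + living end → free monomer + living end, rate k4*[living end] as long as [monomer in chains] is above zero (k = 0.0310 /s)

In Sunday's, half of the quenching turnover is done by 0.0768 min, while half of the growth turnover takes until 2.00 min. After 4.00 min, Sunday's holds 30.0 % of quenched substrate against a toll of 30.0 %, and Friday's holds 18.0 % against a toll of 18.0 %.

The runs were computed with constants of no real substance; noise was put on by code.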